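**Retrosynthetic overview**
1. Last bond: C14–C15, made by hydrozirconation of a C21 terminal enyne (ring B half, C15≡C15') and palladium-catalysed coupling with a C19 (E)-iodotetraene (ring A half, C14–I). Both halves already carry their palmitate, so this step ends the synthesis.
2. Ring A half: C11=C12 and C7=C8 by two Horner–Wadsworth–Emmons olefinations from a C10 epoxy aldehyde, itself from (4R,6R)-4-hydroxy-2,2,6-trimethylcyclohexanone by enol triflate carbonylation and Katsuki–Sharpless epoxidation (C5, C6).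
3. Ring B half: C11'=C12' by Horner–Wadsworth–Emmons olefination of a C15 aldehyde made from (R)-α-ionone (C9'=C10' olefination, allylic oxidation at C3', hydride reduction). Both chain phosphonates come from one (E)-3-iodo-2-methylallyl alcohol.
4. Rings: the cyclohexane of ring A and the cyclohexene of ring B come with the starting materials. The only ring made is the C5–C6 oxirane, closed before any chain carbon is attached.
5. Enabling feature: C14 and C15 are adjacent unhindered CH sp2 carbons in the middle of the chain (the C20 methyl sits on C13). The stereocentres of ring A (C3, C5, C6) and ring B (C3', C6') and both esters lie at least eight bonds away, so an alkyne at C15 and an iodide on C14 can be joined without touching them.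

Key step: step 25

Assumption: (4R,6R)-4-hydroxy-2,2,6-trimethylcyclohexanone and (R)-α-ionone are bought as single enantiomers; positions are cited in carotenoid numbering (C1–C20 for the ring A half, C1'–C20' for the ring B half).

**Route**

Step 1
Reactants: 1 prop-2-yn-1-ol
Product: 3 (2E)-3-iodo-2-methylprop-2-en-1-ol, via alkenylalane 2 (not isolated)
Conditions: AlMe3 (3 equiv), Cp2ZrCl2 (0.25 equiv), CH2Cl2, 0 °C to rt; then I2, THF, −30 to 0 °C
Reagents that add atoms: trimethylaluminium (C[Al](C)C); iodine (II)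
Why: Zirconium-catalysed carboalumination (Negishi) adds methyl and aluminium syn across the alkyne with methyl on the internal carbon, and iodinolysis of the C–Al bond with retention should give the (E)-iodoalkene as one isomer.

Step 2
Reactants: 3 (2E)-3-iodo-2-methylprop-2-en-1-ol
Product: 4 (1E)-3-bromo-1-iodo-2-methylprop-1-ene
Conditions: CBr4, PPh3, CH2Cl2, 0 °C
Reagents that add atoms: carbon tetrabromide (BrC(Br)(Br)Br)
Why: Appel bromination of a primary allylic alcohol is an SN2 process that leaves the vinyl iodide and the alkene geometry untouched.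

Step 3
Reactants: 4 (1E)-3-bromo-1-iodo-2-methylprop-1-ene
Product: 5 diethyl [(2E)-3-iodo-2-methylprop-2-en-1-yl]phosphonate
Conditions: P(OEt)3 (neat), 90 °C
Reagents that add atoms: triethyl phosphite (CCOP(OCC)OCC)
Why: Michaelis–Arbuzov reaction at the primary allylic bromide; the vinyl C–I bond does not react with a phosphite in the absence of a metal catalyst.

Step 4
Reactants: 3 (2E)-3-iodo-2-methylprop-2-en-1-ol; 6 ethynyltrimethylsilane
Product: 7 (2E)-2-methyl-5-(trimethylsilyl)pent-2-en-4-yn-1-ol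
Conditions: PdCl2(PPh3)2 (2 mol%), CuI (4 mol%), Et3N, THF, rt
Reagents that add atoms: none
Why: Sonogashira coupling of the vinyl iodide proceeds with retention of the (E) geometry and tolerates the free alcohol.

Step 5
Reactants: 7 (2E)-2-methyl-5-(trimethylsilyl)pent-2-en-4-yn-1-ol
Product: 8 [(3E)-5-bromo-4-methylpent-3-en-1-yn-1-yl]trimethylsilane
Conditions: CBr4, PPh3, CH2Cl2, 0 °C
Reagents that add atoms: carbon tetrabromide (BrC(Br)(Br)Br)
Why: Appel bromination at the primary allylic position, with the silyl-capped enyne as a spectator.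

Step 6
Reactants: 8 [(3E)-5-bromo-4-methylpent-3-en-1-yn-1-yl]trimethylsilane
Product: 9 diethyl [(2E)-2-methyl-5-(trimethylsilyl)pent-2-en-4-yn-1-yl]phosphonate
Conditions: P(OEt)3 (neat), 110 °C
Reagents that add atoms: triethyl phosphite (CCOP(OCC)OCC)
Why: Michaelis–Arbuzov reaction at the primary allylic bromide gives the enyne phosphonate with the alkene geometry unchanged.

Step 7
Reactants: 10 (4R,6R)-4-hydroxy-2,2,6-trimethylcyclohexan-1-one
Product: 11 (4R,6R)-4-[(tert-butyldimethylsilyl)oxy]-2,2,6-trimethylcyclohexan-1-one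
Conditions: TBSCl, imidazole, DMF, rt
Reagents that add atoms: tert-butyldimethylsilyl chloride (CC(C)(C)[Si](C)(C)Cl)
Why: Standard silylation of the secondary alcohol protects O3 through the base and hydride steps that follow.

Step 8
Reactants: 11 silyl ether of the hydroxy ketone
Product: 13 (4R)-4-[(tert-butyldimethylsilyl)oxy]-2,6,6-trimethylcyclohex-1-en-1-yl trifluoromethanesulfonate, via lithium enolate 12 (not isolated)
Conditions: LiN(i-Pr)2, THF, −78 °C; then PhNTf2, −78 to 0 °C
Reagents that add atoms: N-phenylbis(trifluoromethanesulfonimide) (O=S(=O)(N(c1ccccc1)S(=O)(=O)C(F)(F)F)C(F)(F)F)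
Why: Enolate O-triflation; the ketone can enolise only toward the methyl-bearing carbon (the other α-carbon is quaternary), so one enol triflate should form, the methyl stereocentre being erased on purpose while C3 is untouched.

Step 9
Reactants: 13 enol triflate
Product: 14 methyl (4R)-4-[(tert-butyldimethylsilyl)oxy]-2,6,6-trimethylcyclohex-1-ene-1-carboxylate
Conditions: Pd(OAc)2 (5 mol%), PPh3 (10 mol%), CO (1 atm), MeOH, Et3N, DMF, 60 °C
Reagents that add atoms: carbon monoxide ([C-]#[O+]); methanol (CO)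
Why: Palladium-catalysed alkoxycarbonylation of an enol triflate (oxidative addition, CO insertion, methanolysis) installs C7 at the ester level.

Step 10
Reactants: 14 unsaturated methyl ester
Product: 15 [(4R)-4-[(tert-butyldimethylsilyl)oxy]-2,6,6-trimethylcyclohex-1-en-1-yl]methanol
Conditions: i-Bu2AlH (2.5 equiv), CH2Cl2, −78 to 0 °C; aq. potassium sodium tartrate
Reagents that add atoms: none
Why: Hydride reduction of the conjugated ester gives the allylic alcohol without touching the silyl ether.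

Step 11
Reactants: 15 allylic alcohol
Product: 16 [(1R,2R,4S)-4-[(tert-butyldimethylsilyl)oxy]-1,2-epoxy-2,6,6-trimethylcyclohexyl]methanol
Conditions: Ti(Oi-Pr)4 (1.0 equiv), diethyl D-(−)-tartrate (1.2 equiv), t-BuOOH (in decane), 4 Å molecular sieves, CH2Cl2, −20 °C
Reagents that add atoms: tert-butyl hydroperoxide (CC(C)(C)OO)
Why: Katsuki–Sharpless asymmetric epoxidation; the titanium D-tartrate complex delivers oxygen to the face of the C5=C6 alkene anti to the C3 silyloxy group (reagent control reinforced by the substrate), which sets C5 and C6 together.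

Step 12
Reactants: 16 epoxy alcohol
Product: 17 (1S,2R,4S)-4-[(tert-butyldimethylsilyl)oxy]-1,2-epoxy-2,6,6-trimethylcyclohexane-1-carbaldehyde
Conditions: SO3·pyridine, DMSO, i-Pr2NEt, CH2Cl2, 0 °C
Reagents that add atoms: none
Why: Parikh–Doering oxidation is non-acidic, so the epoxide should survive, and the aldehyde has no α-hydrogen to epimerise.

Step 13
Reactants: 17 C10 epoxy aldehyde; 18 diethyl [(2E)-3-cyano-2-methylprop-2-en-1-yl]phosphonate
Product: 20 (2E,4E)-5-[(1S,2R,4S)-4-[(tert-butyldimethylsilyl)oxy]-1,2-epoxy-2,6,6-trimethylcyclohexyl]-3-methylpenta-2,4-dienenitrile, via sodium phosphonate carbanion 19 (not isolated)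
Conditions: 18, NaN(SiMe3)2, THF, −78 °C; then 17, −78 to 0 °C
Reagents that add atoms: none
Why: Horner–Wadsworth–Emmons olefination with the stabilised allylic phosphonate anion should form C7=C8 trans and give the (7E,9E)-dienenitrile, any (9Z) isomer being removed by chromatography.

Step 14
Reactants: 20 silylated C15 epoxy nitrile
Product: 21 (2E,4E)-5-[(1S,2R,4S)-1,2-epoxy-4-hydroxy-2,6,6-trimethylcyclohexyl]-3-methylpenta-2,4-dienenitrile
Conditions: Bu4NF, THF, 0 °C to rt
Reagents that add atoms: none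
Why: Fluoride-mediated desilylation frees O3 under conditions to which the epoxide and the dienenitrile are inert.

Step 15
Reactants: 21 C15 epoxy hydroxy nitrile
Product: 23 (2E,4E)-5-[(1S,2R,4S)-1,2-epoxy-4-hydroxy-2,6,6-trimethylcyclohexyl]-3-methylpenta-2,4-dienal, via aluminio-aldimine 22 (not isolated)
Conditions: i-Bu2AlH (2.3 equiv), CH2Cl2, −78 °C; then wet silica gel, 0 °C
Reagents that add atoms: water (O)
Why: Partial hydride reduction of a nitrile; the first equivalent forms the aluminium alkoxide, the second adds once to the nitrile, and hydrolysis of the imine on wet silica gives the aldehyde without acid, so the vinyl epoxide should not rearrange.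

Step 16
Reactants: 23 C15 epoxy hydroxy aldehyde; 24 hexadecanoyl chloride
Product: 25 (2E,4E)-5-[(1S,2R,4S)-1,2-epoxy-4-(hexadecanoyloxy)-2,6,6-trimethylcyclohexyl]-3-methylpenta-2,4-dienal
Conditions: pyridine, DMAP (cat.), CH2Cl2, 0 °C to rt
Reagents that add atoms: none
Why: DMAP-catalysed acylation under basic conditions installs the first palmitate with retention at C3.

Step 17
Reactants: 25 C15 epoxy aldehyde palmitate; 5 iodoallyl phosphonate
Product: 27 (1S,3R,4S)-3,4-epoxy-4-[(1E,3E,5E,7E)-8-iodo-3,7-dimethylocta-1,3,5,7-tetraen-1-yl]-3,5,5-trimethylcyclohexyl hexadecanoate, via sodium phosphonate carbanion 26 (not isolated)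
Conditions: 5, NaN(SiMe3)2, THF, −78 °C; then 25, −78 to −20 °C, dark
Reagents that add atoms: none
Why: Horner–Wadsworth–Emmons olefination of the enal with the allylic phosphonate should form C11=C12 trans and carries the preformed (13E)-iodoalkene in unchanged, the ester being inert to the stabilised carbanion.

Step 18
Reactants: 28 (R)-α-ionone; 29 diethyl (cyanomethyl)phosphonate
Product: 31 (2E,4E)-3-methyl-5-[(1R)-2,6,6-trimethylcyclohex-2-en-1-yl]penta-2,4-dienenitrile, via sodium phosphonate carbanion 30 (not isolated)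
Conditions: 29, NaH, THF, 0 °C; then 28, rt
Reagents that add atoms: none
Why: Horner–Wadsworth–Emmons olefination of the methyl ketone with the preformed anion (no excess base, so the doubly allylic C6' centre is not deprotonated) should favour the (9'E) nitrile, the (9'Z) isomer being removed by chromatography.

Step 19
Reactants: 31 (R)-α-ionylideneacetonitrile
Product: 32 (2E,4E)-3-methyl-5-[(1R)-2,6,6-trimethyl-4-oxocyclohex-2-en-1-yl]penta-2,4-dienenitrile
Conditions: t-BuOOH (70% in water), Rh2(cap)4 (1 mol%, cap = caprolactamate), NaHCO3, CH2Cl2, rt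
Reagents that add atoms: tert-butyl hydroperoxide (CC(C)(C)OO)
Why: Dirhodium-catalysed allylic oxidation with tert-butyl hydroperoxide converts the ring allylic CH2 (C3') into the enone carbonyl under near-neutral conditions that should leave C6' configurationally intact.

Step 20
Reactants: 32 ring enone nitrile
Product: 33 (2E,4E)-5-[(1R,4R)-4-hydroxy-2,6,6-trimethylcyclohex-2-en-1-yl]-3-methylpenta-2,4-dienenitrile
Conditions: LiBH(s-Bu)3, THF, −78 °C; then H2O
Reagents that add atoms: none
Why: 1,2-Reduction of the ring enone by a bulky hydride; equatorial attack anti to the axial C1' methyl, which is syn-axial to C3' in the half-chair that holds the C6' chain pseudoaxial, should give the 3',6'-trans (3'R) alcohol.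

Step 21
Reactants: 33 (3'R,6'R)-hydroxy nitrile
Product: 35 (2E,4E)-5-[(1R,4R)-4-hydroxy-2,6,6-trimethylcyclohex-2-en-1-yl]-3-methylpenta-2,4-dienal, via aluminio-aldimine 34 (not isolated)
Conditions: i-Bu2AlH (2.3 equiv), CH2Cl2, −78 °C; then wet silica gel, 0 °C
Reagents that add atoms: water (O)
Why: Partial hydride reduction of the nitrile after alkoxide formation, with acid-free hydrolysis of the imine so that the allylic C3' alcohol is not ionised.

Step 22
Reactants: 35 C15 hydroxy aldehyde of the ring B series; 24 hexadecanoyl chloride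
Product: 36 (1R,4R)-3,5,5-trimethyl-4-[(1E,3E)-3-methyl-5-oxopenta-1,3-dien-1-yl]cyclohex-2-en-1-yl hexadecanoate
Conditions: pyridine, DMAP (cat.), CH2Cl2, 0 °C to rt
Reagents that add atoms: none
Why: DMAP-catalysed acylation installs the second palmitate with retention at C3', because only the O–H bond is broken.

Step 23
Reactants: 36 C15 aldehyde palmitate of the ring B series; 9 enyne phosphonate
Product: 38 (1R,4R)-4-[(1E,3E,5E,7E)-3,7-dimethyl-10-(trimethylsilyl)deca-1,3,5,7-tetraen-9-yn-1-yl]-3,5,5-trimethylcyclohex-2-en-1-yl hexadecanoate, via sodium phosphonate carbanion 37 (not isolated)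
Conditions: 9, NaN(SiMe3)2, THF, −78 °C; then 36, −78 to −20 °C, dark
Reagents that add atoms: none
Why: Horner–Wadsworth–Emmons olefination should form C11'=C12' trans and brings in C12'–C15 with the preformed (13'E) alkene and the silyl-capped alkyne.

Step 24
Reactants: 38 silylated C21 enyne
Product: 39 (1R,4R)-4-[(1E,3E,5E,7E)-3,7-dimethyldeca-1,3,5,7-tetraen-9-yn-1-yl]-3,5,5-trimethylcyclohex-2-en-1-yl hexadecanoate
Conditions: Bu4NF, AcOH (1:1), THF, 0 °C
Reagents that add atoms: none
Why: Buffered fluoride cleaves the alkynyl C–Si bond without hydrolysing the palmitate.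

Step 25
Reactants: 39 C21 terminal enyne (ring B half); 27 C19 iodotetraene (ring A half)
Product: 41 (3S,5R,6S,3'R,6'R)-5,6-epoxy-5,6-dihydro-β,ε-carotene-3,3'-diyl dihexadecanoate, via alkenylzirconocene chloride 40 (not isolated)
Conditions: 39 (1.2 equiv), Cp2Zr(H)Cl (1.25 equiv), THF, rt, 30 min, dark; then 27 (1.0 equiv), Pd2(dba)3 (2.5 mol%), P(2-furyl)3 (10 mol%), THF, rt, dark, argon
Reagents that add atoms: none
Why: Cp2Zr(H)Cl adds syn and with terminal regiochemistry across the C15≡C15' alkyne of 39, placing zirconium on C15 and fixing the (15E) geometry; zerovalent palladium then inserts into the C14–I bond of 27, the alkenyl group passes from zirconium to palladium, and reductive elimination forms the C14–C15 bond with retention at both sp2 carbons. The closest known reaction type is the hydrozirconation and palladium-catalysed alkenyl–alkenyl (Negishi-type) coupling of terminal enynes with (E)-2-methyl-1-iodoalkenes used to build retinoid and carotenoid polyenes. No ring is closed and no stereocentre is created; the one new stereo element, the C15=C15' double bond, is controlled by the cis addition of Zr–H, while C13=C14 is carried in from 27. The step needs chemoselectivity: the alkyne must react before the hindered secondary C3' palmitate, the vinyl iodide before the allylic C3' ester, and the 5,6-epoxide must meet no strong Lewis acid. This should be secured by the unhindered CH termini at C14 and C15, by the distance of all five stereocentres and both esters from the reacting atoms, by leaving out any zinc halide, and by the weakly donating tri(2-furyl)phosphine, which favours oxidative addition to C–I over ionisation of the allylic ester. Working in the dark at room temperature should keep the new nonaene all-trans.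

**Compound list**

1 | prop-2-yn-1-ol | C#CCO | starting material
2 | dimethylaluminium (2E)-3-(dimethylalumanyl)-2-methylprop-2-en-1-olate | C[Al](C)OC/C(C)=C/[Al](C)C | intermediate
3 | (2E)-3-iodo-2-methylprop-2-en-1-ol | OC/C(C)=C/I | intermediate
4 | (1E)-3-bromo-1-iodo-2-methylprop-1-ene | BrC/C(C)=C/I | intermediate
5 | diethyl [(2E)-3-iodo-2-methylprop-2-en-1-yl]phosphonate | CCOP(=O)(C/C(C)=C/I)OCC | intermediate
6 | ethynyltrimethylsilane | C#C[Si](C)(C)C | starting material
7 | (2E)-2-methyl-5-(trimethylsilyl)pent-2-en-4-yn-1-ol | OC/C(C)=C/C#C[Si](C)(C)C | intermediate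
8 | [(3E)-5-bromo-4-methylpent-3-en-1-yn-1-yl]trimethylsilane | BrC/C(C)=C/C#C[Si](C)(C)C | intermediate
9 | diethyl [(2E)-2-methyl-5-(trimethylsilyl)pent-2-en-4-yn-1-yl]phosphonate | CCOP(=O)(C/C(C)=C/C#C[Si](C)(C)C)OCC | intermediate
10 | (4R,6R)-4-hydroxy-2,2,6-trimethylcyclohexan-1-one | O[C@H]1CC(C)(C)C(=O)[C@H](C)C1 | starting material
11 | (4R,6R)-4-[(tert-butyldimethylsilyl)oxy]-2,2,6-trimethylcyclohexan-1-one | CC(C)(C)[Si](C)(C)O[C@H]1CC(C)(C)C(=O)[C@H](C)C1 | intermediate
12 | lithium (4R)-4-[(tert-butyldimethylsilyl)oxy]-2,6,6-trimethylcyclohex-1-en-1-olate | CC(C)(C)[Si](C)(C)O[C@H]1CC(C)(C)C(O[Li])=C(C)C1 | intermediate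
13 | (4R)-4-[(tert-butyldimethylsilyl)oxy]-2,6,6-trimethylcyclohex-1-en-1-yl trifluoromethanesulfonate | CC(C)(C)[Si](C)(C)O[C@H]1CC(C)(C)C(OS(=O)(=O)C(F)(F)F)=C(C)C1 | intermediate
14 | methyl (4R)-4-[(tert-butyldimethylsilyl)oxy]-2,6,6-trimethylcyclohex-1-ene-1-carboxylate | CC(C)(C)[Si](C)(C)O[C@H]1CC(C)(C)C(C(=O)OC)=C(C)C1 | intermediate
15 | [(4R)-4-[(tert-butyldimethylsilyl)oxy]-2,6,6-trimethylcyclohex-1-en-1-yl]methanol | CC(C)(C)[Si](C)(C)O[C@H]1CC(C)(C)C(CO)=C(C)C1 | intermediate
16 | [(1R,2R,4S)-4-[(tert-butyldimethylsilyl)oxy]-1,2-epoxy-2,6,6-trimethylcyclohexyl]methanol (epoxide anti to the silyloxy group) | CC(C)(C)[Si](C)(C)O[C@H]1CC(C)(C)[C@]2(CO)O[C@]2(C)C1 | intermediate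
17 | (1S,2R,4S)-4-[(tert-butyldimethylsilyl)oxy]-1,2-epoxy-2,6,6-trimethylcyclohexane-1-carbaldehyde | CC(C)(C)[Si](C)(C)O[C@H]1CC(C)(C)[C@]2(C=O)O[C@]2(C)C1 | intermediate
18 | diethyl [(2E)-3-cyano-2-methylprop-2-en-1-yl]phosphonate | CCOP(=O)(C/C(C)=C/C#N)OCC | starting material
19 | sodium salt of the α-carbanion of 18 | [Na+].CCOP(=O)([CH-]/C(C)=C/C#N)OCC | intermediate
20 | (2E,4E)-5-[(1S,2R,4S)-4-[(tert-butyldimethylsilyl)oxy]-1,2-epoxy-2,6,6-trimethylcyclohexyl]-3-methylpenta-2,4-dienenitrile | CC(C)(C)[Si](C)(C)O[C@H]1CC(C)(C)[C@]2(/C=C/C(C)=C/C#N)O[C@]2(C)C1 | intermediate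
21 | (2E,4E)-5-[(1S,2R,4S)-1,2-epoxy-4-hydroxy-2,6,6-trimethylcyclohexyl]-3-methylpenta-2,4-dienenitrile | O[C@H]1CC(C)(C)[C@]2(/C=C/C(C)=C/C#N)O[C@]2(C)C1 | intermediate
22 | O-(diisobutylaluminium) alkoxide N-(diisobutylaluminio) aldimine derived from 21 | CC(C)C[Al](CC(C)C)O[C@H]1CC(C)(C)[C@]2(/C=C/C(C)=C/C=N[Al](CC(C)C)CC(C)C)O[C@]2(C)C1 | intermediate
23 | (2E,4E)-5-[(1S,2R,4S)-1,2-epoxy-4-hydroxy-2,6,6-trimethylcyclohexyl]-3-methylpenta-2,4-dienal | O[C@H]1CC(C)(C)[C@]2(/C=C/C(C)=C/C=O)O[C@]2(C)C1 | intermediate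
24 | hexadecanoyl chloride (palmitoyl chloride) | CCCCCCCCCCCCCCCC(=O)Cl | starting material
25 | (2E,4E)-5-[(1S,2R,4S)-1,2-epoxy-4-(hexadecanoyloxy)-2,6,6-trimethylcyclohexyl]-3-methylpenta-2,4-dienal | CCCCCCCCCCCCCCCC(=O)O[C@H]1CC(C)(C)[C@]2(/C=C/C(C)=C/C=O)O[C@]2(C)C1 | intermediate
26 | sodium salt of the α-carbanion of 5 | [Na+].CCOP(=O)([CH-]/C(C)=C/I)OCC | intermediate
27 | (1S,3R,4S)-3,4-epoxy-4-[(1E,3E,5E,7E)-8-iodo-3,7-dimethylocta-1,3,5,7-tetraen-1-yl]-3,5,5-trimethylcyclohexyl hexadecanoate | CCCCCCCCCCCCCCCC(=O)O[C@H]1CC(C)(C)[C@]2(/C=C/C(C)=C/C=C/C(C)=C/I)O[C@]2(C)C1 | intermediate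
28 | (R)-α-ionone, (3E)-4-[(1R)-2,6,6-trimethylcyclohex-2-en-1-yl]but-3-en-2-one | CC(=O)/C=C/[C@H]1C(C)=CCCC1(C)C | starting material
29 | diethyl (cyanomethyl)phosphonate | CCOP(=O)(CC#N)OCC | starting material
30 | sodium salt of the α-carbanion of 29 | [Na+].CCOP(=O)([CH-]C#N)OCC | intermediate
31 | (2E,4E)-3-methyl-5-[(1R)-2,6,6-trimethylcyclohex-2-en-1-yl]penta-2,4-dienenitrile | N#C/C=C(C)/C=C/[C@H]1C(C)=CCCC1(C)C | intermediate
32 | (2E,4E)-3-methyl-5-[(1R)-2,6,6-trimethyl-4-oxocyclohex-2-en-1-yl]penta-2,4-dienenitrile | N#C/C=C(C)/C=C/[C@H]1C(C)=CC(=O)CC1(C)C | intermediate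
33 | (2E,4E)-5-[(1R,4R)-4-hydroxy-2,6,6-trimethylcyclohex-2-en-1-yl]-3-methylpenta-2,4-dienenitrile | N#C/C=C(C)/C=C/[C@H]1C(C)=C[C@H](O)CC1(C)C | intermediate
34 | O-(diisobutylaluminium) alkoxide N-(diisobutylaluminio) aldimine derived from 33 | CC(C)C[Al](CC(C)C)N=C/C=C(C)/C=C/[C@H]1C(C)=C[C@H](O[Al](CC(C)C)CC(C)C)CC1(C)C | intermediate
35 | (2E,4E)-5-[(1R,4R)-4-hydroxy-2,6,6-trimethylcyclohex-2-en-1-yl]-3-methylpenta-2,4-dienal | O=C/C=C(C)/C=C/[C@H]1C(C)=C[C@H](O)CC1(C)C | intermediate
36 | (1R,4R)-3,5,5-trimethyl-4-[(1E,3E)-3-methyl-5-oxopenta-1,3-dien-1-yl]cyclohex-2-en-1-yl hexadecanoate | O=C/C=C(C)/C=C/[C@H]1C(C)=C[C@H](OC(=O)CCCCCCCCCCCCCCC)CC1(C)C | intermediate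
37 | sodium salt of the α-carbanion of 9 | [Na+].CCOP(=O)([CH-]/C(C)=C/C#C[Si](C)(C)C)OCC | intermediate
38 | (1R,4R)-4-[(1E,3E,5E,7E)-3,7-dimethyl-10-(trimethylsilyl)deca-1,3,5,7-tetraen-9-yn-1-yl]-3,5,5-trimethylcyclohex-2-en-1-yl hexadecanoate | C[Si](C)(C)C#C/C=C(C)/C=C/C=C(C)/C=C/[C@H]1C(C)=C[C@H](OC(=O)CCCCCCCCCCCCCCC)CC1(C)C | intermediate
39 | (1R,4R)-4-[(1E,3E,5E,7E)-3,7-dimethyldeca-1,3,5,7-tetraen-9-yn-1-yl]-3,5,5-trimethylcyclohex-2-en-1-yl hexadecanoate | C#C/C=C(C)/C=C/C=C(C)/C=C/[C@H]1C(C)=C[C@H](OC(=O)CCCCCCCCCCCCCCC)CC1(C)C | intermediate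
40 | chlorobis(cyclopentadienyl)[(1E,3E,5E,7E,9E)-10-[(1R,4R)-4-(hexadecanoyloxy)-2,6,6-trimethylcyclohex-2-en-1-yl]-4,8-dimethyldeca-1,3,5,7,9-pentaen-1-yl]zirconium (cyclopentadienyl rings drawn sigma-bonded) | Cl[Zr](/C=C/C=C(C)/C=C/C=C(C)/C=C/[C@H]1C(C)=C[C@H](OC(=O)CCCCCCCCCCCCCCC)CC1(C)C)(C1C=CC=C1)C1C=CC=C1 | intermediate
41 | (3S,5R,6S,3'R,6'R)-5,6-epoxy-5,6-dihydro-β,ε-carotene-3,3'-diyl dihexadecanoate (lutein 5,6-epoxide dipalmitate) | CCCCCCCCCCCCCCCC(=O)O[C@H]1CC(C)(C)[C@]2(/C=C/C(C)=C/C=C/C(C)=C/C=C/C=C(C)/C=C/C=C(C)/C=C/[C@H]3C(C)=C[C@H](OC(=O)CCCCCCCCCCCCCCC)CC3(C)C)O[C@]2(C)C1 | target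

**Step count and risks**

Total step count: 25. Longest linear sequence: 12 steps (steps 7 to 17, then step 25).

Steps most likely to fail:

1. Step 25. The zirconium hydride may reduce the C3' palmitate in competition with the alkyne, the transfer of the alkenyl group from zirconium to palladium may be too slow, or zerovalent palladium may ionise the allylic C3' ester. Fallback, setting out from 39 and coming back to the route at 41: 39 is hydrostannated under palladium catalysis (Bu3SnH, PdCl2(PPh3)2, THF, 0 °C) to the (1E)-dienylstannane (1R,4R)-4-[(1E,3E,5E,7E,9E)-3,7-dimethyl-10-(tributylstannyl)deca-1,3,5,7,9-pentaen-1-yl]-3,5,5-trimethylcyclohex-2-en-1-yl hexadecanoate F1. After purification, F1 is joined to 27 by a Stille coupling (Pd2(dba)3, AsPh3, N-methylpyrrolidone, rt, dark), which forms the same C14–C15 bond with a neutral tin nucleophile and without any metal hydride near the esters or the epoxide.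

2. Step 20. The hydride may be delivered to the wrong face of the C3' carbonyl (poor facial selectivity), or the basic reagent may epimerise C6'. Fallback, setting out from 32 and coming back at 36: the ketone is reduced with a small hydride under Luche conditions (NaBH4, CeCl3·7H2O, MeOH, −40 °C), where axial attack should favour the 3',6'-cis alcohol (2E,4E)-5-[(1R,4S)-4-hydroxy-2,6,6-trimethylcyclohex-2-en-1-yl]-3-methylpenta-2,4-dienenitrile F2, separable from its epimer 33 as a diastereomer. F2 is reduced with i-Bu2AlH as in step 21 to the cis hydroxy aldehyde (2E,4E)-5-[(1R,4S)-4-hydroxy-2,6,6-trimethylcyclohex-2-en-1-yl]-3-methylpenta-2,4-dienal F3. A Mitsunobu esterification of F3 with hexadecanoic acid (PPh3, diisopropyl azodicarboxylate, toluene, 0 °C) then installs the palmitate with inversion at C3' and gives 36 directly.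

3. Step 19. Hydrogen abstraction may occur at the doubly allylic C6'–H instead of C3', the dienenitrile may be over-oxidised, or C6' may lose its configuration once it becomes the γ-position of the enone. Fallback, setting out from 28 and coming back at 33, so that the ring is oxygenated before the chain is extended:
   - 28 is converted with ethylene glycol, triethyl orthoformate and pyridinium p-toluenesulfonate into the dioxolane 2-methyl-2-[(E)-2-[(1R)-2,6,6-trimethylcyclohex-2-en-1-yl]ethenyl]-1,3-dioxolane F4.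
   - Allylic oxidation of F4 under the conditions of step 19 should give the ring enone 4-[(E)-2-(2-methyl-1,3-dioxolan-2-yl)ethenyl]-(4R)-3,5,5-trimethylcyclohex-2-en-1-one F5.
   - Reduction with LiBH(s-Bu)3 as in step 20 should give the trans alcohol (1R,4R)-3,5,5-trimethyl-4-[(E)-2-(2-methyl-1,3-dioxolan-2-yl)ethenyl]cyclohex-2-en-1-ol F6.
   - Mild hydrolysis (pyridinium p-toluenesulfonate, aqueous acetone, rt) frees (3R,6R)-3-hydroxy-α-ionone F7.
   - Olefination of F7 with two equivalents of carbanion 30 as in step 18 returns 33.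

**Further compounds**

F1 | step 25 | (1R,4R)-4-[(1E,3E,5E,7E,9E)-3,7-dimethyl-10-(tributylstannyl)deca-1,3,5,7,9-pentaen-1-yl]-3,5,5-trimethylcyclohex-2-en-1-yl hexadecanoate | CCCC[Sn](CCCC)(CCCC)/C=C/C=C(C)/C=C/C=C(C)/C=C/[C@H]1C(C)=C[C@H](OC(=O)CCCCCCCCCCCCCCC)CC1(C)C
F2 | step 20 | (2E,4E)-5-[(1R,4S)-4-hydroxy-2,6,6-trimethylcyclohex-2-en-1-yl]-3-methylpenta-2,4-dienenitrile | N#C/C=C(C)/C=C/[C@H]1C(C)=C[C@@H](O)CC1(C)C
F3 | step 20 | (2E,4E)-5-[(1R,4S)-4-hydroxy-2,6,6-trimethylcyclohex-2-en-1-yl]-3-methylpenta-2,4-dienal | O=C/C=C(C)/C=C/[C@H]1C(C)=C[C@@H](O)CC1(C)C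
F4 | step 19 | 2-methyl-2-[(E)-2-[(1R)-2,6,6-trimethylcyclohex-2-en-1-yl]ethenyl]-1,3-dioxolane | CC1(/C=C/[C@H]2C(C)=CCCC2(C)C)OCCO1
F5 | step 19 | (4R)-3,5,5-trimethyl-4-[(E)-2-(2-methyl-1,3-dioxolan-2-yl)ethenyl]cyclohex-2-en-1-one | CC1(/C=C/[C@H]2C(C)=CC(=O)CC2(C)C)OCCO1
F6 | step 19 | (1R,4R)-3,5,5-trimethyl-4-[(E)-2-(2-methyl-1,3-dioxolan-2-yl)ethenyl]cyclohex-2-en-1-ol | CC1(/C=C/[C@H]2C(C)=C[C@H](O)CC2(C)C)OCCO1
F7 | step 19 | (3E)-4-[(1R,4R)-4-hydroxy-2,6,6-trimethylcyclohex-2-en-1-yl]but-3-en-2-one | CC(=O)/C=C/[C@H]1C(C)=C[C@H](O)CC1(C)C
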